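**Plan**

- Feature used: in the cyclohexane ring the oxygen-bearing carbons C1, C3 and C5 stand 1,3 to one another. With C5 at the ketone level the ring is two β-hydroxy ketones (C5-C6-C1 and C5-C4-C3) that share one carbonyl group.
- Cuts: (a) three benzyl groups; (b) the O3-acyl bond together with the C5-H bond (Evans-Tishchenko, O-benzylvanillin as acyl and hydride source); (c) C6-C1 and C4-C3 together. This leaves a three-carbon acetonyl O-benzylvanillate and a four-carbon 2,4-dioxobutanoate.
- Helpers: a CO2H on C6 gives a regiospecific enolate and leaves as CO2. An ethyl enol ether at C3 hides the aldehyde while C1 is a ketone and leaves as ethanol. C5 stays a ketone until O3 is acylated, so 5-OH never competes.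
- Forward: two achiral chains are made (two steps and one step). One flask then runs decarboxylative aldol C6 to C1, enol ether hydrolysis and aldol closure C4 to C3, which builds the only carbocycle. The Tishchenko step and hydrogenolysis follow.
- Stereochemistry: C1 comes from the copper (S,S)-t-Bu-box catalyst, C3 and C4 from the chair closure governed by C1, and C5 from hydride delivery out of the O3 hemiacetal.

Key step: step 4

Remark: the SMILES is read as the 3,4-diester of (-)-quinic acid, (1R,3R,4S,5R), with 1-OH, O3 and O4 on one ring face and 5-OH and CO2H on the other. Quinic acid numbering is used for ring and pre-ring atoms. ArCO = 4-(benzyloxy)-3-methoxybenzoyl. (S,S)-t-Bu-box = 2,2'-(propane-2,2-diyl)bis[(4S)-4-tert-butyl-4,5-dihydro-1,3-oxazole].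

**Route**

Step 1
Reactants: 1 4-(benzyloxy)-3-methoxybenzoic acid; 2 tert-butyl 4-chloro-3-oxobutanoate
Product: 3 tert-butyl 4-{[4-(benzyloxy)-3-methoxybenzoyl]oxy}-3-oxobutanoate
Conditions: KHCO3 (1.1 equiv), NaI (10 mol %), DMF, rt
Reagents that add atoms: none
Why: Iodide-assisted SN2 displacement of the primary α-keto chloride by the carboxylate should work because bicarbonate is too weak to deprotonate the β-keto ester, so the active methylene stays out of play and no stereocentre is involved.

Step 2
Reactants: 3 tert-butyl 4-{[4-(benzyloxy)-3-methoxybenzoyl]oxy}-3-oxobutanoate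
Product: 4 4-{[4-(benzyloxy)-3-methoxybenzoyl]oxy}-3-oxobutanoic acid
Conditions: TFA/CH2Cl2 1:2, 0 °C; evaporated cold, used at once
Reagents that add atoms: none
Why: Acidolysis of the tert-butyl ester (loss of isobutene) frees the β-keto acid without base, the aryl ester and the aryl benzyl ether tolerate cold TFA, and cold handling holds back early decarboxylation.

Step 3
Reactants: 5 ethyl vinyl ether; 6 oxalyl chloride; 7 benzyl alcohol
Product: 9 benzyl (E)-4-ethoxy-2-oxobut-3-enoate, via acid chloride 8 (not isolated)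
Conditions: 5 + 6, CH2Cl2, 0 °C to rt; then 7, Et3N, CH2Cl2, -20 °C
Reagents that add atoms: none
Why: Electrophilic acylation of the enol ether at its β-carbon by oxalyl chloride and loss of HCl gives the (E)-configured push-pull enone acid chloride, which benzyl alcohol esterifies (known acylation of vinyl ethers).

Step 4
Reactants: 4 4-{[4-(benzyloxy)-3-methoxybenzoyl]oxy}-3-oxobutanoic acid; 9 benzyl (E)-4-ethoxy-2-oxobut-3-enoate
Product: 12 benzyl (1S,3R,4R)-4-{[4-(benzyloxy)-3-methoxybenzoyl]oxy}-1,3-dihydroxy-5-oxocyclohexane-1-carboxylate, via enol ether carbinol 10 (not isolated), via keto aldehyde 11 (not isolated)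
Conditions: Cu(OTf)2 (10 mol %), (S,S)-t-Bu-box (11 mol %), THF, 0 °C to rt; then 1 M aq HCl, 0 °C; then NaHCO3 to pH 7-8, rt (one flask, no isolation)
Reagents that add atoms: water, O
Why: Proposed new method: keto ester 9 sits as an O,O-chelate in the plane of the square-planar divalent copper complex while the carboxylate of 4 binds at an apical site, so the C6 enol carbon adds to the C1 ketone and CO2 leaves (10); aqueous acid then hydrolyses the enol ether, inert as a vinylogous ester in 9 but electron-rich once C1 is sp3, to aldehyde 11, and at pH 7-8 the copper-bound acyloxy ketone enolises towards C4 and attacks C3. The closest known reaction types are the metal-bis(oxazoline)-catalysed decarboxylative aldol addition of β-keto acids to β,γ-unsaturated α-keto esters, which proceeds 1,2, and the aldol ring closure of 1,5-keto aldehydes known from the Ferrier carbocyclisation; the 4-alkoxy group on the acceptor and the joining of both events in one flask are new. The one ring formed, the cyclohexanone, closes in the 6-(enolendo)-exo-trig mode through a chair. C1 is set by the ligand, whose tert-butyl group next to the bound ketone oxygen shields the Re face so that C6 enters on the Si face; C3 is set by C1, because in the chair with CO2Bn equatorial and 1-OH axial the aldehyde oxygen takes the axial site where 1-OH can hydrogen-bond to it (attack on the Si face of C3); C4 follows from the chelated (Z)-enolate in the same chair, which puts its ester equatorial and cis to O3. The step needs attack by C6 and not C4, secured by the carboxyl helper on C6; 1,2- and not 1,4-addition, secured by delivery inside the copper coordination sphere, from which C3 is out of reach; and an aldehyde that never coexists with the C1 ketone, secured by the enol ether switch. Both helpers leave in the same flask as CO2 and ethanol.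

Step 5
Reactants: 12 benzyl (1S,3R,4R)-4-{[4-(benzyloxy)-3-methoxybenzoyl]oxy}-1,3-dihydroxy-5-oxocyclohexane-1-carboxylate; 13 4-(benzyloxy)-3-methoxybenzaldehyde
Product: 14 benzyl (1R,3R,4S,5R)-3,4-bis{[4-(benzyloxy)-3-methoxybenzoyl]oxy}-1,5-dihydroxycyclohexane-1-carboxylate
Conditions: SmI2 (30 mol %, premixed with 13), 13 (4 equiv), THF, -10 °C
Reagents that add atoms: none
Why: Evans-Tishchenko reduction: the secondary axial 3-OH (the tertiary 1-OH is too hindered) forms a hemiacetal with 13 on trivalent samarium and its C-H is delivered through a six-membered transition state to the axial face of the C5 ketone, which at once makes the 3-ester, leaves 5-OH free and sets C5 with its hydroxyl equatorial, anti to O3 and cis to CO2Bn, under non-basic conditions that spare the β-oxygenated ketone.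

Step 6
Reactants: 14 benzyl (1R,3R,4S,5R)-3,4-bis{[4-(benzyloxy)-3-methoxybenzoyl]oxy}-1,5-dihydroxycyclohexane-1-carboxylate
Product: 15 burkinabin A, (1R,3R,4S,5R)-1,5-dihydroxy-3,4-bis[(4-hydroxy-3-methoxybenzoyl)oxy]cyclohexane-1-carboxylic acid
Conditions: H2 (1 atm), 10% Pd/C, EtOAc/THF 1:1, rt
Reagents that add atoms: none
Why: Hydrogenolysis of the two aryl benzyl ethers and the benzyl ester under neutral conditions frees both phenols and the acid without touching the aryl esters or any stereocentre and without the base that would make the esters migrate.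

**Compound list**

1 | 4-(benzyloxy)-3-methoxybenzoic acid | COc1cc(C(=O)O)ccc1OCc1ccccc1 | starting material
2 | tert-butyl 4-chloro-3-oxobutanoate | CC(C)(C)OC(=O)CC(=O)CCl | starting material
3 | tert-butyl 4-{[4-(benzyloxy)-3-methoxybenzoyl]oxy}-3-oxobutanoate | COc1cc(C(=O)OCC(=O)CC(=O)OC(C)(C)C)ccc1OCc1ccccc1 | intermediate
4 | 4-{[4-(benzyloxy)-3-methoxybenzoyl]oxy}-3-oxobutanoic acid | COc1cc(C(=O)OCC(=O)CC(=O)O)ccc1OCc1ccccc1 | intermediate
5 | ethyl vinyl ether | C=COCC | starting material
6 | oxalyl chloride | O=C(Cl)C(=O)Cl | starting material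
7 | benzyl alcohol | OCc1ccccc1 | starting material
8 | (E)-4-ethoxy-2-oxobut-3-enoyl chloride | CCO/C=C/C(=O)C(=O)Cl | intermediate
9 | benzyl (E)-4-ethoxy-2-oxobut-3-enoate | CCO/C=C/C(=O)C(=O)OCc1ccccc1 | intermediate
10 | benzyl (2R,3E)-2-(3-{[4-(benzyloxy)-3-methoxybenzoyl]oxy}-2-oxopropyl)-4-ethoxy-2-hydroxybut-3-enoate | COc1cc(C(=O)OCC(=O)C[C@](O)(C(=O)OCc2ccccc2)/C=C/OCC)ccc1OCc1ccccc1 | intermediate
11 | benzyl (2S)-5-{[4-(benzyloxy)-3-methoxybenzoyl]oxy}-2-hydroxy-4-oxo-2-(2-oxoethyl)pentanoate | COc1cc(C(=O)OCC(=O)C[C@](O)(C(=O)OCc2ccccc2)CC=O)ccc1OCc1ccccc1 | intermediate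
12 | benzyl (1S,3R,4R)-4-{[4-(benzyloxy)-3-methoxybenzoyl]oxy}-1,3-dihydroxy-5-oxocyclohexane-1-carboxylate | COc1cc(C(=O)O[C@H]2C(=O)C[C@](O)(C(=O)OCc3ccccc3)C[C@H]2O)ccc1OCc1ccccc1 | intermediate
13 | 4-(benzyloxy)-3-methoxybenzaldehyde | COc1cc(C=O)ccc1OCc1ccccc1 | starting material
14 | benzyl (1R,3R,4S,5R)-3,4-bis{[4-(benzyloxy)-3-methoxybenzoyl]oxy}-1,5-dihydroxycyclohexane-1-carboxylate | COc1cc(C(=O)O[C@H]2[C@H](O)C[C@](O)(C(=O)OCc3ccccc3)C[C@H]2OC(=O)c2ccc(OCc3ccccc3)c(OC)c2)ccc1OCc1ccccc1 | intermediate
15 | burkinabin A | COc1cc(C(=O)O[C@H]2[C@H](O)C[C@](O)(C(=O)O)C[C@H]2OC(=O)c2ccc(O)c(OC)c2)ccc1O | target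

Total steps: 6. Longest linear sequence: 5 steps (1, 2, 4, 5, 6).

**Steps most likely to fail**

1. Step 4 (labelled step).
   - What may go wrong:
     - conjugate attack of C6 at C3, followed by expulsion of ethoxide;
     - capture of the enol of 4 by the oxadiene of 9;
     - loss of water across C1-C2 from the β-hydroxy aldehyde before C4 closes;
     - ester shift from O4 to O3, or epimerisation at C4, during the neutral hold;
     - poor facial selectivity at C3.
   - Fallback (known chemistry, sets out from 4 and returns at 11): dibenzyl oxalate is mono-allylated with allylmagnesium bromide (THF, -78 °C) to benzyl 2-oxopent-4-enoate F1, a plain α-keto ester without a conjugate position. Decarboxylative aldol addition of 4 to F1 under the same Cu(OTf)2/(S,S)-t-Bu-box catalysis gives benzyl (2S)-2-(3-{[4-(benzyloxy)-3-methoxybenzoyl]oxy}-2-oxopropyl)-2-hydroxypent-4-enoate F2, which is isolated. Lemieux-Johnson cleavage of the terminal alkene (OsO4 cat., NaIO4, 2,6-lutidine, dioxane/H2O) gives 11, which is closed to 12 with NaHCO3 as in step 4. The aldehyde carbon is thus carried as an alkene instead of an enol ether, and the two bonds are made in two operations.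

2. Step 5.
   - What may go wrong:
     - retro-aldol opening of the doubly β-hydroxylated ketone on the samarium alkoxide;
     - reductive loss of the α-acyloxy group by unconsumed divalent samarium;
     - hemiacetal formation at O1;
     - sluggish hydride transfer from the electron-rich aldehyde.
   - Fallback (sets out from 12 and returns at 15): reduction and acylation are separated, and 5-OH is hidden in a lactone. Evans-Saksena reduction (Me4NBH(OAc)3, MeCN/AcOH, -20 °C), directed by 1-OH and 3-OH, gives benzyl 4-O-[4-(benzyloxy)-3-methoxybenzoyl]quinate F3. TsOH·H2O (cat.) in warm toluene closes 5-OH onto the ester to 4-O-[4-(benzyloxy)-3-methoxybenzoyl]-1,5-quinide F4. Acid 1 is turned with 6 and catalytic DMF into 4-(benzyloxy)-3-methoxybenzoyl chloride F5, which acylates the secondary 3-OH of F4 (pyridine, DMAP cat., CH2Cl2, 0 °C) to 3,4-bis-O-[4-(benzyloxy)-3-methoxybenzoyl]-1,5-quinide F6. Hydrogenolysis (H2, 10% Pd/C) gives 3,4-di-O-vanilloyl-1,5-quinide F7, and 1 M aq HCl/THF opens the lactone to 15.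

3. Step 1.
   - What may go wrong:
     - enolisation of the chloro keto ester, followed by self-alkylation or ring closure to a furanone;
     - slow substitution.
   - Fallback (sets out from 1 and returns at 3): the β-keto ester is built by acylation instead of substitution. Acid 1 is alkylated with tert-butyl bromoacetate (K2CO3, DMF) to tert-butyl {[4-(benzyloxy)-3-methoxybenzoyl]oxy}acetate F8. TFA gives {[4-(benzyloxy)-3-methoxybenzoyl]oxy}acetic acid F9. Coupling with Meldrum's acid (DCC, DMAP, CH2Cl2) gives 5-(2-{[4-(benzyloxy)-3-methoxybenzoyl]oxy}-1-hydroxyethylidene)-2,2-dimethyl-1,3-dioxane-4,6-dione F10. Heating F10 with tert-butanol in toluene gives 3 through the acyl ketene.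

**Further compounds**

F1 | step 4 | benzyl 2-oxopent-4-enoate | C=CCC(=O)C(=O)OCc1ccccc1
F2 | step 4 | benzyl (2S)-2-(3-{[4-(benzyloxy)-3-methoxybenzoyl]oxy}-2-oxopropyl)-2-hydroxypent-4-enoate | COc1cc(C(=O)OCC(=O)C[C@](O)(C(=O)OCc2ccccc2)CC=C)ccc1OCc1ccccc1
F3 | step 5 | benzyl 4-O-[4-(benzyloxy)-3-methoxybenzoyl]quinate | COc1cc(C(=O)O[C@H]2[C@H](O)C[C@](O)(C(=O)OCc3ccccc3)C[C@H]2O)ccc1OCc1ccccc1
F4 | step 5 | 4-O-[4-(benzyloxy)-3-methoxybenzoyl]-1,5-quinide | COc1cc(C(=O)O[C@H]2[C@H](O3)C[C@](O)(C3=O)C[C@H]2O)ccc1OCc1ccccc1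
F5 | step 5 | 4-(benzyloxy)-3-methoxybenzoyl chloride | COc1cc(C(=O)Cl)ccc1OCc1ccccc1
F6 | step 5 | 3,4-bis-O-[4-(benzyloxy)-3-methoxybenzoyl]-1,5-quinide | COc1cc(C(=O)O[C@H]2[C@H](O3)C[C@](O)(C3=O)C[C@H]2OC(=O)c2ccc(OCc3ccccc3)c(OC)c2)ccc1OCc1ccccc1
F7 | step 5 | 3,4-di-O-vanilloyl-1,5-quinide | COc1cc(C(=O)O[C@H]2[C@H](O3)C[C@](O)(C3=O)C[C@H]2OC(=O)c2ccc(O)c(OC)c2)ccc1O
F8 | step 1 | tert-butyl {[4-(benzyloxy)-3-methoxybenzoyl]oxy}acetate | COc1cc(C(=O)OCC(=O)OC(C)(C)C)ccc1OCc1ccccc1
F9 | step 1 | {[4-(benzyloxy)-3-methoxybenzoyl]oxy}acetic acid | COc1cc(C(=O)OCC(=O)O)ccc1OCc1ccccc1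
F10 | step 1 | 5-(2-{[4-(benzyloxy)-3-methoxybenzoyl]oxy}-1-hydroxyethylidene)-2,2-dimethyl-1,3-dioxane-4,6-dione | COc1cc(C(=O)OCC(O)=C2C(=O)OC(C)(C)OC2=O)ccc1OCc1ccccc1
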